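**Retrosynthetic overview**

1. Target 18 ⇐ 17 (fluoride desilylation) ⇐ keto lactone 16, by chelation-controlled Zn(BH4)2 reduction of the C7' ketone, so that C7' is read off C3.
2. 16 ⇐ trans aryl cyclopropyl ketone 12 + CO2 (13): formal insertion of CO2 into the cyclopropane σ-bond between the ring CH2 and the acyl-bearing carbon, making C5–O1 and C2–C3 in one operation (three-membered ring → five-membered ring).
3. Enabling feature: C5 and C3 of the oxolanone both sit on C4, so C3–C4–C5 can be tied into a cyclopropane. C3 also carries the benzylic carbinol carbon C7', which at the ketone level makes that cyclopropane an acceptor whose ring-opened enolate carbon is C3. The remaining ring atoms O1–C2(=O) are then CO2 itself.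
4. 12 ⇐ cyclopropanecarbaldehyde 7 + aryllithium 10 (then oxidation); 7 ⇐ asymmetric Simmons–Smith cyclopropanation of E-allylic alcohol 5, which sets C4, the one centre that has to be carried.
5. 5 ⇐ silylated eugenol 2 + methyl acrylate 3 (cross-metathesis, then i-Bu2AlH). Ring order: cyclopropane (step 4, temporary), then the lactone (step 9); both arenes are bought.

Key step: step 9

Notation: Ar = 3-methoxy-4-[(triisopropylsilyl)oxy]phenyl; lactone atoms are O1, C2 (C=O), C3, C4, C5; C7' is the carbinol carbon on C3.

Remark (assumption): the (4R,5R)-dioxaborolane is chosen on the assumption that 5 reacts with the same facial sense as (E)-cinnamyl alcohol, which gives the (1S,2S)-cyclopropane with this controller; if the sense were opposite, the (4S,5S) controller would be used.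

**Route**

Step 1
Reactants: 1 eugenol (4-allyl-2-methoxyphenol)
Product: 2 (4-allyl-2-methoxyphenoxy)triisopropylsilane
Conditions: i-Pr3SiCl, imidazole, DMF, rt
Reagents that add atoms: triisopropylsilyl chloride, CC(C)[Si](Cl)(C(C)C)C(C)C
Why: Imidazole-promoted O-silylation of the phenol gives a hindered aryl silyl ether that should survive zinc carbenoid, organolithium, MgI2 and hydride conditions and come off last with fluoride.

Step 2
Reactants: 2 (4-allyl-2-methoxyphenoxy)triisopropylsilane; 3 methyl acrylate
Product: 4 methyl (2E)-4-Ar-but-2-enoate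
Conditions: second-generation Hoveyda–Grubbs catalyst RuCl2(H2IMes)(=CH-C6H4-2-O-i-Pr) (3 mol %), 1,4-benzoquinone (10 mol %), 3 (4 equiv), CH2Cl2, 40 °C
Reagents that add atoms: none
Why: Olefin cross-metathesis of a terminal allyl arene with an acrylate, a partner that hardly homodimerises, should give the thermodynamically preferred E-enoate, and benzoquinone should suppress hydride-induced migration of the allyl double bond.

Step 3
Reactants: 4 methyl (2E)-4-Ar-but-2-enoate
Product: 5 (2E)-4-Ar-but-2-en-1-ol
Conditions: i-Bu2AlH (2.3 equiv), CH2Cl2, −78 °C; aq. potassium sodium tartrate work-up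
Reagents that add atoms: none
Why: 1,2-Reduction of the conjugated ester by i-Bu2AlH at low temperature should give the E-allylic alcohol without touching the alkene or the silyl ether.

Step 4
Reactants: 5 (2E)-4-Ar-but-2-en-1-ol
Product: 6 [(1S,2R)-2-(ArCH2)cyclopropyl]methanol
Conditions: Zn(CH2I)2·DME (2.2 equiv, from Et2Zn, CH2I2 and DME), (4R,5R)-2-butyl-N,N,N',N'-tetramethyl-1,3,2-dioxaborolane-4,5-dicarboxamide (1.2 equiv), CH2Cl2, −10 °C to rt; aq. NaOH work-up
Reagents that add atoms: diiodomethane, ICI
Why: Simmons–Smith cyclopropanation in its dioxaborolane-controlled asymmetric (Charette) form: the zinc alkoxide of 5 binds the chiral boronate, which directs CH2 transfer to one alkene face, and the stereospecific syn addition turns the E-alkene into the trans-cyclopropane, so the future C4 centre (R) is set here.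

Step 5
Reactants: 6 [(1S,2R)-2-(ArCH2)cyclopropyl]methanol
Product: 7 (1S,2R)-2-(ArCH2)cyclopropane-1-carbaldehyde
Conditions: Dess–Martin periodinane, NaHCO3, CH2Cl2, 0 °C to rt
Reagents that add atoms: none
Why: Dess–Martin oxidation under buffered conditions should give the aldehyde without opening the cyclopropane, and the aldehyde-bearing ring carbon loses its stereochemical role in step 9 anyway.

Step 6
Reactants: 8 4-bromo-2-methoxyphenol
Product: 9 (4-bromo-2-methoxyphenoxy)triisopropylsilane
Conditions: i-Pr3SiCl, imidazole, DMF, rt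
Reagents that add atoms: triisopropylsilyl chloride, CC(C)[Si](Cl)(C(C)C)C(C)C
Why: The same phenol O-silylation as in step 1 masks the acidic OH before bromine–lithium exchange.

Step 7
Reactants: 9 (4-bromo-2-methoxyphenoxy)triisopropylsilane; 7 (1S,2R)-2-(ArCH2)cyclopropane-1-carbaldehyde
Product: 11 Ar[(1S,2R)-2-(ArCH2)cyclopropyl]methanol (both carbinol epimers), via aryllithium 10 (not isolated)
Conditions: 9, n-BuLi, THF, −78 °C; then 7, −78 °C; H2O quench
Reagents that add atoms: none
Why: Bromine–lithium exchange followed by 1,2-addition of the aryllithium to the aldehyde; the new carbinol centre is uncontrolled and irrelevant because it is oxidised in step 8.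

Step 8
Reactants: 11 Ar[(1S,2R)-2-(ArCH2)cyclopropyl]methanol (both carbinol epimers)
Product: 12 Ar[(1S,2R)-2-(ArCH2)cyclopropyl]methanone
Conditions: Dess–Martin periodinane, NaHCO3, CH2Cl2, 0 °C to rt
Reagents that add atoms: none
Why: Buffered Dess–Martin oxidation of the benzylic cyclopropyl carbinol (avoiding acid-promoted cyclopropylcarbinyl opening) installs the aryl ketone that turns the cyclopropane into an acceptor.

Step 9
Reactants: 12 Ar[(1S,2R)-2-(ArCH2)cyclopropyl]methanone; 13 carbon dioxide
Product: 16 (3S,4R)-3-(ArCO)-4-(ArCH2)oxolan-2-one, via γ-iodo magnesium enolate 14 (not isolated), via magnesium β-keto carboxylate 15 (not isolated)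
Conditions: MgI2 (1.2 equiv), CO2 (10 bar), THF, 60 °C, sealed vessel; aq. citric acid work-up
Reagents that add atoms: none
Why: Proposed new method: Mg2+ bound to the aryl ketone lets iodide open the cyclopropane at its unsubstituted CH2 (homo-conjugate SN2 cleavage of the CH2–C(acyl) σ-bond) to give the γ-iodo magnesium enolate 14, whose carbon adds to CO2 to form the C2–C3 bond as the magnesium-chelated β-keto carboxylate 15, and the carboxylate oxygen then displaces the primary iodide to form the C5–O1 bond and return MgI2. The closest known reaction types are the MgI2-promoted ring expansions of acceptor cyclopropanes (spirocyclopropyl oxindoles, cyclopropyl ketones and amides) with imines, aldehydes and isocyanates, the halide-catalysed insertion of CO2 into epoxides and aziridines, and the magnesium-mediated carboxylation of ketone enolates with CO2; what is new is CO2 as the two-atom partner of a cyclopropyl ketone. The lactone closes by 5-exo-tet O-alkylation, so that overall CO2 is inserted into a C–C σ-bond and the three-membered ring becomes the five-membered one. C4 keeps the configuration of the cyclopropane because none of its bonds is broken, while C3, the acidic methine of a 1,3-dicarbonyl, should equilibrate to the more stable trans arrangement with the C4 benzyl group (3S). The step needs cleavage of the CH2–C3 bond rather than the CH(benzyl)–C3 bond and C- rather than O-trapping of the enolate: the first is secured because only the unsubstituted ring carbon offers a primary SN2 site both to iodide and to the closing carboxylate, while opening at the benzyl-bearing carbon has no cation-stabilising group and is reversible, and the second by magnesium chelation of the carboxylate under CO2 pressure.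

Step 10
Reactants: 16 (3S,4R)-3-(ArCO)-4-(ArCH2)oxolan-2-one
Product: 17 (3S,4R)-3-[(S)-Ar(hydroxy)methyl]-4-(ArCH2)oxolan-2-one
Conditions: Zn(BH4)2 (1.5 equiv), Et2O, −78 to −20 °C; aq. work-up
Reagents that add atoms: none
Why: Chelation-controlled 1,2-reduction: zinc bridges the ketone and lactone carbonyl oxygens and hydride should attack the ketone face on the side of C3–H, anti to C4 and its benzyl group, which gives the syn (7'S) carbinol.

Step 11
Reactants: 17 (3S,4R)-3-[(S)-Ar(hydroxy)methyl]-4-(ArCH2)oxolan-2-one
Product: 18 (3S,4R)-3-[(S)-hydroxy(4-hydroxy-3-methoxyphenyl)methyl]-4-[(4-hydroxy-3-methoxyphenyl)methyl]oxolan-2-one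
Conditions: Bu4NF (2.4 equiv), AcOH (2.4 equiv), THF, 0 °C
Reagents that add atoms: none
Why: Fluoride cleavage of the two aryl silyl ethers, buffered with acetic acid so that neither phenoxide nor alkoxide persists, should free both phenols without retro-aldol cleavage of the β-hydroxy lactone.

**Compound list**

1 | eugenol (4-allyl-2-methoxyphenol) | C=CCc1ccc(O)c(OC)c1 | starting material
2 | (4-allyl-2-methoxyphenoxy)triisopropylsilane | C=CCc1ccc(O[Si](C(C)C)(C(C)C)C(C)C)c(OC)c1 | intermediate
3 | methyl acrylate | C=CC(=O)OC | starting material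
4 | methyl (2E)-4-{3-methoxy-4-[(triisopropylsilyl)oxy]phenyl}but-2-enoate | COC(=O)/C=C/Cc1ccc(O[Si](C(C)C)(C(C)C)C(C)C)c(OC)c1 | intermediate
5 | (2E)-4-{3-methoxy-4-[(triisopropylsilyl)oxy]phenyl}but-2-en-1-ol | OC/C=C/Cc1ccc(O[Si](C(C)C)(C(C)C)C(C)C)c(OC)c1 | intermediate
6 | [(1S,2R)-2-(ArCH2)cyclopropyl]methanol | COc1cc(C[C@H]2C[C@@H]2CO)ccc1O[Si](C(C)C)(C(C)C)C(C)C | intermediate
7 | (1S,2R)-2-(ArCH2)cyclopropane-1-carbaldehyde | COc1cc(C[C@H]2C[C@@H]2C=O)ccc1O[Si](C(C)C)(C(C)C)C(C)C | intermediate
8 | 4-bromo-2-methoxyphenol | COc1cc(Br)ccc1O | starting material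
9 | (4-bromo-2-methoxyphenoxy)triisopropylsilane | COc1cc(Br)ccc1O[Si](C(C)C)(C(C)C)C(C)C | intermediate
10 | {3-methoxy-4-[(triisopropylsilyl)oxy]phenyl}lithium (aryllithium, not isolated) | COc1cc([Li])ccc1O[Si](C(C)C)(C(C)C)C(C)C | intermediate
11 | Ar[(1S,2R)-2-(ArCH2)cyclopropyl]methanol, both carbinol epimers | COc1cc(C[C@H]2C[C@@H]2C(O)c2ccc(O[Si](C(C)C)(C(C)C)C(C)C)c(OC)c2)ccc1O[Si](C(C)C)(C(C)C)C(C)C | intermediate
12 | Ar[(1S,2R)-2-(ArCH2)cyclopropyl]methanone | COc1cc(C[C@H]2C[C@@H]2C(=O)c2ccc(O[Si](C(C)C)(C(C)C)C(C)C)c(OC)c2)ccc1O[Si](C(C)C)(C(C)C)C(C)C | intermediate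
13 | carbon dioxide | O=C=O | starting material
14 | iodomagnesium (1Z,3R)-1-Ar-3-(ArCH2)-4-iodobut-1-en-1-olate (γ-iodo magnesium enolate, not isolated) | COc1cc(C[C@@H](CI)/C=C(\O[Mg]I)c2ccc(O[Si](C(C)C)(C(C)C)C(C)C)c(OC)c2)ccc1O[Si](C(C)C)(C(C)C)C(C)C | intermediate
15 | iodomagnesium (3R)-2-(ArCO)-3-(ArCH2)-4-iodobutanoate, C2 epimers (magnesium β-keto carboxylate, not isolated) | COc1cc(C[C@@H](CI)C(C(=O)O[Mg]I)C(=O)c2ccc(O[Si](C(C)C)(C(C)C)C(C)C)c(OC)c2)ccc1O[Si](C(C)C)(C(C)C)C(C)C | intermediate
16 | (3S,4R)-3-(ArCO)-4-(ArCH2)oxolan-2-one | COc1cc(C[C@H]2COC(=O)[C@@H]2C(=O)c2ccc(O[Si](C(C)C)(C(C)C)C(C)C)c(OC)c2)ccc1O[Si](C(C)C)(C(C)C)C(C)C | intermediate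
17 | (3S,4R)-3-[(S)-Ar(hydroxy)methyl]-4-(ArCH2)oxolan-2-one | COc1cc(C[C@H]2COC(=O)[C@@H]2[C@H](O)c2ccc(O[Si](C(C)C)(C(C)C)C(C)C)c(OC)c2)ccc1O[Si](C(C)C)(C(C)C)C(C)C | intermediate
18 | (3S,4R)-3-[(S)-hydroxy(4-hydroxy-3-methoxyphenyl)methyl]-4-[(4-hydroxy-3-methoxyphenyl)methyl]oxolan-2-one | COc1cc(C[C@H]2COC(=O)[C@@H]2[C@H](O)c2ccc(O)c(OC)c2)ccc1O | target

**Step count**

Total steps: 11. Longest linear sequence: 10 (steps 1–5 and 7–11, from eugenol 1).

**Steps most likely to fail**

1. Step 9 (proposed new method). The magnesium enolate may fail to capture CO2 faster than it recloses to the cyclopropane or O-alkylates to a dihydrofuran (Cloke–Wilson-type isomerisation), or iodide may open the ring at the benzyl-bearing carbon. The fallback sets out from 12 and separates the two bond formations with known reactions. Me3SiI (CH2Cl2, −78 to 0 °C) would open the cyclopropane to the γ-iodo trimethylsilyl enol ether F1, which is hydrolysed on aqueous work-up to the γ-iodo ketone F2. CsOAc (DMF, rt) would displace the primary iodide to give the acetate F3, and mild methanolysis (K2CO3, MeOH, 0 °C) would give the γ-hydroxy ketone F4. ClCO2Me and pyridine (CH2Cl2, 0 °C) would give the methyl carbonate F5. LiN(SiMe3)2 (2.2 equiv, THF, −78 to 0 °C) would then effect an intramolecular Claisen-type C-acylation of the ketone enolate by the carbonate (5-exo-trig, loss of methoxide). The fallback comes back to the route at 16, before step 10.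

2. Step 10. Facial selectivity may be poor if the slowly reacting, electron-rich aryl ketone is reduced through a non-chelated transition state, and C3 may epimerise. The fallback sets out from 16 and moves facial control from the substrate to a catalyst. A Noyori–Ikariya asymmetric transfer hydrogenation with RuCl(p-cymene)[(S,S)-TsDPEN] in HCO2H/Et3N (5:2) at rt should select the ketone face independently of chelation. This catalyst enantiomer is expected to give the S carbinol by analogy with simple aryl alkyl ketones, and the labile C3 centre should funnel to the trans lactone. The fallback comes back at 17 and makes no new compound (F0).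

3. Step 11. Fluoride may generate phenoxide or alkoxide that triggers retro-aldol cleavage of the β-hydroxy lactone, or loss or epimerisation of the benzylic hydroxyl through a para-quinone methide. The fallback sets out from 16 and changes the order of events. Both silyl ethers would be removed at the ketone stage, where no aldol-type fragility exists (Bu4NF, AcOH, THF, 0 °C), to give the diphenol keto lactone (3S,4R)-3-(4-hydroxy-3-methoxybenzoyl)-4-[(4-hydroxy-3-methoxyphenyl)methyl]oxolan-2-one F6. This would then be reduced with Zn(BH4)2 (extra hydride for the two phenols, Et2O/THF, −78 to −20 °C) under the same chelation control. The fallback comes back at 18.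

**Further compounds**

F1 | step 9 | {[(1Z,3R)-1-Ar-3-(ArCH2)-4-iodobut-1-en-1-yl]oxy}trimethylsilane | COc1cc(C[C@@H](CI)/C=C(\O[Si](C)(C)C)c2ccc(O[Si](C(C)C)(C(C)C)C(C)C)c(OC)c2)ccc1O[Si](C(C)C)(C(C)C)C(C)C
F2 | step 9 | (3R)-1-Ar-3-(ArCH2)-4-iodobutan-1-one | COc1cc(C[C@@H](CI)CC(=O)c2ccc(O[Si](C(C)C)(C(C)C)C(C)C)c(OC)c2)ccc1O[Si](C(C)C)(C(C)C)C(C)C
F3 | step 9 | (2R)-4-Ar-2-(ArCH2)-4-oxobutyl acetate | COc1cc(C[C@@H](COC(C)=O)CC(=O)c2ccc(O[Si](C(C)C)(C(C)C)C(C)C)c(OC)c2)ccc1O[Si](C(C)C)(C(C)C)C(C)C
F4 | step 9 | (3R)-1-Ar-3-(ArCH2)-4-hydroxybutan-1-one | COc1cc(C[C@@H](CO)CC(=O)c2ccc(O[Si](C(C)C)(C(C)C)C(C)C)c(OC)c2)ccc1O[Si](C(C)C)(C(C)C)C(C)C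
F5 | step 9 | (2R)-4-Ar-2-(ArCH2)-4-oxobutyl methyl carbonate | COc1cc(C[C@@H](COC(=O)OC)CC(=O)c2ccc(O[Si](C(C)C)(C(C)C)C(C)C)c(OC)c2)ccc1O[Si](C(C)C)(C(C)C)C(C)C
F0 | step 10 | none | none
F6 | step 11 | (3S,4R)-3-(4-hydroxy-3-methoxybenzoyl)-4-[(4-hydroxy-3-methoxyphenyl)methyl]oxolan-2-one | COc1cc(C[C@H]2COC(=O)[C@@H]2C(=O)c2ccc(O)c(OC)c2)ccc1O
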